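Slowness is the trouble here: at 6.00 h the readings are still climbing, so before comparing runs you must estimate where each one stops.

| flask | solid substrate | capture agent | remark | time |
|---|---|---|---|---|
| green | 1.6 M | 0.20 M | run made earlier |  |
| ochre | 1.6 M | 0.60 M | run made earlier |  |
| violet | 1.6 M | 1.7 M | run made earlier |  |
| teal | 1.7 M | 0.48 M | run made earlier |  |
| summer | 1.6 M | 0.480 M |  | 12 h |
| midnight | 0.80 M | 1.00 M |  | 12 h |
| autumn | 1.0 M | 0.480 M |  | 12 h |
| noon | 1.6 M | 0.250 M |  | 12 h |
| spring | 2.5 M | 1.50 M |  | 12 h |

| green: time / h | green: target / % | ochre: time / h | ochre: target / % | violet: time / h | violet: target / % | teal: time / h | teal: target / % |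
|---|---|---|---|---|---|---|---|
| 0.500 | 1.5 | 0.500 | 1.7 | 0.500 | 1.7 | 0.500 | 1.9 |
| 1.50 | 14.5 | 0.833 | 4.8 | 0.833 | 3.3 | 0.833 | 7.9 |
| 3.00 | 34.0 | 1.50 | 15.6 | 1.50 | 11.1 | 1.50 | 13.7 |
| 4.00 | 39.7 | 3.00 | 29.0 | 3.00 | 18.5 | 3.00 | 28.8 |
| 6.00 | 49.2 | 6.00 | 39.9 | 6.00 | 21.3 | 6.00 | 42.7 |

(scatter of a reading: 1 percentage point)

1. the flasks put in order of amount of target, in percent of the solid substrate charged, best first, at 12 h (summer / midnight / autumn / noon / spring)
2. the amount of target, in percent of the solid substrate charged of the flask you put first, at 12 h
3. the amount of target, in percent of the solid substrate charged of the flask you put last, at 12 h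

- solid substrate is a solid; its amount is given per volume of the solution
- at the start none of the solid substrate is in solution
- what has only dissolved of solid substrate counts as not reacted

Read the 3.00 h row against the 6.00 h row. Suppose the gap to the plateau shrinks by one factor q in each 3.00 h, counted from zero and ignoring the induction. The plateau is then the 3.00 h reading divided by (one minus q). Green has q = 0.447 and a plateau reading of 61.5 %. Violet has q = 0.151 and reads 21.8 %.

I assume that capture agent competes with the step to target for one intermediate and is consumed one for one. Trapping per target made is then κ·c(capture agent), so c(capture agent) decays as exp(−κ·c(target)). The balance is: b·c(target) plus capture agent consumed equals solid substrate charged, where b is the substrate spent per target outside the trap.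

Taking green's small capture charge as consumed gives b = 1.42. Violet's balance then gives 3.00 M⁻¹. This is the capture factor κ, a selectivity factor: trapped made per target made, per molar of capture agent. By this reckoning green keeps 5.21 % of its capture agent, which is consistent with the assumption but does not test it.

One Newton step on the balance, started from 1/(b + κ·c(capture agent)), gives my plateaus: noon 59.7 %, summer 50.2 %, autumn 44.8 %, spring 29.1 %, midnight 27.5 %. Spring and midnight differ by 1.6 percentage points against a scatter of 1 point in a reading, so I hold their order loosely. With green's q, noon at 12 h comes to 57.3 %.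

The forecast, holding that “capture agent diverts or kills the productive pathway”, gives noon > summer > autumn > spring > midnight, with 58 % on top and 21 % at the bottom.

The flasks give noon > summer > autumn > spring > midnight, with noon at 56.8 % and midnight at 29.0 %.

    starting material ⇌ intermediate A (K = 1.41, k = 0.0216 min⁻¹)
    intermediate A ⇌ intermediate B (K = 0.151, k = 0.107 min⁻¹)
    intermediate A → target (k = 0.00757 min⁻¹)
    intermediate B → side product (k = 0.0223 min⁻¹)
    intermediate B ⇌ intermediate C (K = 21.0, k = 0.00244 min⁻¹)
    capture agent + intermediate A → trapped intermediate (k = 0.0199 M⁻¹ min⁻¹)
    solid substrate ⇌ starting material, rate k7*(cs7 - [starting material]) while solid is left; crystals form when [starting material] > cs7 (solubility = 0.990 M, k = 0.265 min⁻¹)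

In midnight at the start, intermediate A is trapped with a pseudo-first-order rate constant of 0.0199 min⁻¹ against 0.00757 min⁻¹ for its step to target, a ratio of 2.63; at 12.0 h, with 54.3 % of its capture agent left, the ratio is 1.43, trapping is still faster than the step to target, and midnight holds 57.1 % trapped intermediate against 29.0 % target. The same κ, in the neighbour of noon with 1.0 M of capture agent, gives 33.4 %, and that flask stands at 34.9 %.

The readings were computed from invented constants; scatter was added.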